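Amounts first: the 5 recipes charge equal amounts of substrate and coupling partner and part in timing and heat. Find how strongly the amount of partner counts.

| flask | substrate | coupling partner | temperature | remark | time |
|---|---|---|---|---|---|
| Tuesday's | 10 mM | 10 mM | 95 °C | run made earlier |  |
| Monday's | 10 mM | 5 mM | 106 °C | run made earlier |  |
| Wednesday's | 10 mM | 20 mM | 95 °C | run made earlier |  |
| beta | 10 mM (fed, over 5.0 min) | 10.0 mM |  | the addition at 60 °C, then warmed to 100 °C; the feed brings no volume worth counting | 12 min |
| gamma | 10 mM | 10.0 mM | 100 °C | everything together at the start | 12 min |
| theta | 10 mM | 10.0 mM |  | everything together at the start at 60 °C, warmed to 100 °C at 5.0 min | 12 min |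
| delta | 10 mM | 10.0 mM (in portions, 3, over 5.0 min) | 100 °C | first portion at the start, last at 5.0 min | 12 min |
| epsilon | 10 mM (fed, over 5.0 min) | 10.0 mM | 100 °C | all else is in the flask from the start; the feed brings no volume worth counting | 12 min |

| run | time / min | double product / % | mono adduct / % |
|---|---|---|---|
| Tuesday's | 3.00 | 5.3 | 21.8 |
| Tuesday's | 6.00 | 12.1 | 29.9 |
| Tuesday's | 10.0 | 20.3 | 30.3 |
| Tuesday's | 12.0 | 22.5 | 33.4 |
| Monday's | 2.00 | 3.3 | 12.3 |
| Monday's | 5.00 | 6.5 | 23.5 |
| Monday's | 10.0 | 9.0 | 25.7 |
| Monday's | 15.0 | 11.7 | 25.8 |
| Wednesday's | 1.00 | 2.6 | 19.2 |
| Wednesday's | 2.50 | 14.2 | 29.5 |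
| Wednesday's | 6.00 | 37.8 | 30.9 |
| Wednesday's | 15.0 | 64.8 | 22.5 |

(readings scatter by 1 percentage point)



- the flask that comes out highest in amount of double product, in percent of the substrate charged, or "all alike" when all lie within 1.5 percentage points (beta / gamma / theta / delta / epsilon / all alike)
- double product at the end, in percent of the substrate charged, beta
- double product at the end, in percent of the substrate charged, gamma
- double product at the end, in percent of the substrate charged, theta
- double product at the end, in percent of the substrate charged, delta
- double product at the end, in percent of the substrate charged, epsilon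

1. Compare Tuesday's and Wednesday's runs, which share temperature and substrate. Wednesday's has twice the partner fraction.

2. Read double product at 6.00 min: 12.1% on Tuesday's run, 37.8% on Wednesday's.

3. Divide the logarithm of that ratio by the logarithm of the ratio of charges: 1.64. Call it the partner exponent: the power to which double product follows the partner fraction at fixed time and temperature, the apparent reaction order. It is a slope on logarithmic axes, and it carries the scatter of 1 percentage point in each reading.

4. Note that the exponent stands above one, so between these two runs double product grew faster than the partner charge.

5. Decide: keep the whole partner in the flask from the start, at 100 °C, which gamma and epsilon both do. Delta holds partner back until 5.0 min, and beta and theta stand at 60 °C until then. The exponent speaks of partner, and gamma and epsilon differ in how the substrate goes in, so it leaves the choice between those two open. This reckoning names two candidates, not a figure.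

6. Set the forecast beside it. It picks gamma: gamma 27.5%, epsilon 25%, delta 23.5%, theta 20.7%, beta 20%. Of theta and beta it says “effectively only about 7 hot minutes”.

    crystals ⇌ released group, rate k1*(cs1 - [released group]) while solid is left; crystals form when [released group] > cs1 (solubility = 4.30 mM, k = 2.56 min⁻¹)
    substrate + coupling partner → mono adduct + released group (k = 16.2 M⁻¹ min⁻¹, Ea = 53.0 kJ mol⁻¹)
    coupling partner + mono adduct → double product + released group (k = 21.7 M⁻¹ min⁻¹, Ea = 62.0 kJ mol⁻¹)
    (constants at 100 °C)

Gamma comes out highest at 26.2%, then epsilon 23.3%, delta 22.4%, theta 19.6%, beta 19.0%; the forecast holds within its tolerance. Gamma's lead does not last: at 120 min gamma holds 34.6% and beta 34.6%, with partner at 0% of its charge in gamma. Now use the exponent on beta: partner at 1.17 of the charge reckons to a rise of 5.5 points, and the computed rise there is 5 points.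

Take the neighbour of beta charged with 0.400 equiv of partner: the exponent gives 4.22% double product. The computed result is 4.10%.

The runs stem from a simulated flask from invented constants; noise was put on by code.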